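**Strategy**

The cyclohexene is disconnected at C3–C4 and C5–C6 (target numbering: C1 OMe, C2 =CH, C3 =C–C7H2OBz, C4 OH, C5 OBz, C6 OH). C7 on C3 and the oxygen on C6 stand para on the ring and are read as the C(=O)–O unit of a 2-pyrone; the cis O4/O5 pair is vinylene carbonate. One enantioselective, endo [4+2] between 3-bromo-2H-pyran-2-one and vinylene carbonate, run under pressure so that the CO2 bridge survives, closes the carbocycle and fixes C3–C6 with O4/O5 anti to O6. The bridgehead bromide then lets O6 transpose the alkene to C2=C3 and deliver the C1 oxygen.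

Key step: step 1

**Remarks on the chemistry (assumptions)**

- 3-Bromo-2H-pyran-2-one is taken as a purchased catalogue reagent.
- In the Why lines and the risk section the atoms keep their target numbers (C1–C7, O1–O7); the systematic names use their own locants.
- The adduct that maps onto the target, which is (1S,4R,5R,6R) in target numbering, is the (1R,4R,7S,8S) endo isomer. Its lactone bridge (O6, C7) lies on one face of the C1–C6 ring; Br, O4 and O5 lie on the other.
- The sense of induction of the ytterbium–BINOL catalyst on this substrate cannot be predicted. A first run shows which antipode of BINOL leads to 3.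

**Route**

Step 1
Reactants: 1 3-bromo-2H-pyran-2-one; 2 vinylene carbonate
Product: 3 (1R,4R,7S,8S)-4-bromo-7,8-(carbonyldioxy)-2-oxabicyclo[2.2.2]oct-5-en-3-one (endo adduct)
Conditions: Yb(OTf)3 (20 mol %), BINOL (24 mol %, the enantiomer that furnishes 3), i-Pr2NEt (48 mol %), 4 Å MS, CH2Cl2, 10 kbar, 20 °C; 2 (2 equiv)
Reagents that add atoms: none
Why: Proposed new method: trivalent ytterbium in the Yb(OTf)3/BINOL/amine complex should bind the pyrone carbonyl at the lone pair syn to the ring oxygen (the other one is blocked by C–Br) and lower the diene LUMO, so that the enediol π bond of 2 adds across pyrone C3 and C6 in a concerted, asynchronous, suprafacial [4+2]; the closest known reactions are the ytterbium–BINOL-catalysed inverse-demand cycloadditions of 3-acceptor-substituted 2-pyrones with enol ethers and the uncatalysed thermal or high-pressure cycloadditions of 1 itself. The one ring formed, the carbocycle C1–C6, closes by intermolecular cycloaddition with both σ bonds (C3–C4, C5–C6) made on the same diene face, and 10 kbar allows this at 20 °C, well below the temperature at which the O–C(=O) bridge is lost as CO2. C4 and C5 are cis because the Z geometry of the dienophile is transferred, and they lie anti to the lactone bridge because the endo transition state is favoured by secondary overlap of the carbonate with the diene and by its smaller volume under pressure. C3 and C6 are bridgeheads, fixed relative to C4/C5 by the bicyclic geometry, so that the absolute configuration of all four centres depends on a single event, the choice of pyrone face left open by the binaphtholate pocket. The step needs endo and enantioface selectivity but no regioselectivity, because 2 is symmetrical.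

Step 2
Reactants: 3 endo adduct; 4 methanol
Product: 6 methyl (1R,4R,5R,6S)-4,5-dihydroxy-7-oxabicyclo[4.1.0]hept-2-ene-3-carboxylate, via bromo triol ester 5 (not isolated)
Conditions: NaOMe (1.15 equiv), MeOH, −20 → 0 °C; AcOH quench
Reagents that add atoms: methanol, CO; sodium methoxide, [Na+].[O-]C
Why: Transesterification by methoxide opens the strained bridged lactone and the cyclic carbonate, and the freed C6 alkoxide then closes onto C1 in an intramolecular anti SN2′ displacement of the now pseudoaxial tertiary allylic bromide (a vinylogous halohydrin-to-epoxide closure) that puts the alkene at C2=C3 in conjugation with the ester, the new C1–O bond being forced onto the face of O6 by the three-membered ring while O4, cis to Br, cannot displace it.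

Step 3
Reactants: 6 epoxy diol ester; 4 methanol
Product: 7 methyl (3S,4S,5R,6R)-4,5,6-trihydroxy-3-methoxycyclohex-1-ene-1-carboxylate
Conditions: CSA (10 mol %), MeOH, 0 → 20 °C
Reagents that add atoms: methanol, CO
Why: Acid-catalysed ring opening of a vinyl epoxide by methanol takes place at the allylic carbon C1 with inversion (SN2-type opening of a γ,δ-epoxy enoate, C6 being deactivated by the adjacent C5–O bond), which places OMe trans to the C6 hydroxyl.

Step 4
Reactants: 7 methoxy triol ester
Product: 8 (1S,2R,3R,6S)-4-(hydroxymethyl)-6-methoxycyclohex-4-ene-1,2,3-triol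
Conditions: i-Bu2AlH (7 equiv), THF, −78 → 0 °C; aq. KNaC4H4O6 (potassium sodium tartrate)
Reagents that add atoms: none
Why: 1,2-Reduction of the conjugated ester by i-Bu2AlH gives the primary allylic alcohol C7 without touching the alkene or any stereocentre, the three hydroxyls being carried as aluminium alkoxides.

Step 5
Reactants: 8 tetraol; 9 benzoyl chloride
Product: 11 [(3S,4R,5R,6R)-5-(benzoyloxy)-4,6-dihydroxy-3-methoxycyclohex-1-en-1-yl]methyl benzoate (CNP0349013.6), via stannylene acetal 10 (not isolated)
Conditions: Bu2SnO (1.1 equiv), MeOH, reflux, evaporate; then BzCl (2.1 equiv), 1,4-dioxane, 0 → 20 °C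
Reagents that add atoms: benzoyl chloride, O=C(Cl)c1ccccc1
Why: Stannylene-directed regioselective acylation: the tin acetal across the cis O4/O5 pair activates the equatorial O5 over the pseudoaxial allylic O4, the primary allylic O7 is the most reactive remaining hydroxyl and O6 between two equatorial substituents the least, the pattern known from the 3,6-di-O-benzoylation of galactopyranosides, of which 8 is the carbocyclic analogue.

**Compound list**

1 | 3-bromo-2H-pyran-2-one | O=C1OC=CC=C1Br | starting material
2 | vinylene carbonate (1,3-dioxol-2-one) | O=C1OC=CO1 | starting material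
3 | (1R,4R,7S,8S)-4-bromo-7,8-(carbonyldioxy)-2-oxabicyclo[2.2.2]oct-5-en-3-one; endo: carbonate syn to C5=C6 and anti to the lactone bridge | O=C1O[C@@H]2C=C[C@@]1(Br)[C@H]3OC(=O)O[C@@H]23 | intermediate
4 | methanol | CO | starting material
5 | methyl (1R,4R,5S,6S)-1-bromo-4,5,6-trihydroxycyclohex-2-ene-1-carboxylate (bromo triol ester) | COC(=O)[C@@]1(Br)C=C[C@@H](O)[C@H](O)[C@@H]1O | intermediate (not isolated)
6 | methyl (1R,4R,5R,6S)-4,5-dihydroxy-7-oxabicyclo[4.1.0]hept-2-ene-3-carboxylate; epoxide on the face opposite the cis-diol | COC(=O)C1=C[C@H]2O[C@H]2[C@H](O)[C@@H]1O | intermediate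
7 | methyl (3S,4S,5R,6R)-4,5,6-trihydroxy-3-methoxycyclohex-1-ene-1-carboxylate | COC(=O)C1=C[C@H](OC)[C@@H](O)[C@H](O)[C@@H]1O | intermediate
8 | (1S,2R,3R,6S)-4-(hydroxymethyl)-6-methoxycyclohex-4-ene-1,2,3-triol | OCC1=C[C@H](OC)[C@@H](O)[C@H](O)[C@@H]1O | intermediate
9 | benzoyl chloride | O=C(Cl)c1ccccc1 | starting material
10 | 4,5-O-dibutylstannylene acetal of 8 (tin bridging O4 and O5 in target numbering, drawn as the monomer) | OCC1=C[C@H](OC)[C@@H](O)[C@@H]2O[Sn](CCCC)(CCCC)O[C@H]12 | intermediate (not isolated)
11 | [(3S,4R,5R,6R)-5-(benzoyloxy)-4,6-dihydroxy-3-methoxycyclohex-1-en-1-yl]methyl benzoate (CNP0349013.6) | CO[C@H]1C=C(COC(=O)c2ccccc2)[C@@H](O)[C@@H](OC(=O)c2ccccc2)[C@@H]1O | target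

**Step count**

Total step count: 5. Longest linear sequence: 5 steps (1 → 3 → 6 → 7 → 8 → 11).

**Steps most likely to fail**

Step 1 (key step). The catalyst holds the pyrone at one point only, so enantioface discrimination may be poor. The carbonate carbonyl of 2 may also compete with the pyrone for the metal, so that the catalysed pathway does not outrun the uncatalysed one. Fallback, setting out from 1 and 2 and returning at 3: the cycloaddition is run without catalyst (neat 2, 10–12 kbar, 25–40 °C), a known type of pressure-driven cycloaddition of 3-bromo-2-pyrone. This should give the racemic endo adduct, that is 3 mixed with its mirror image, the (1S,4S,7R,8R) adduct F1. The enantiomers are separated by preparative chromatography on an amylose tris(3,5-dimethylphenylcarbamate) phase; the bromine atom allows the absolute configuration to be assigned by anomalous dispersion. The route is rejoined at 3.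

Step 2. After ring opening, the alkoxide may fail to close cleanly on C1. Competing processes are loss of HBr with aromatisation, a hydride shift from C4 to C3 once the carbonate is cleaved, and Payne migration of the new epoxide towards C5. Fallback, setting out from 3 and returning at 7: the bromide is given up as a leaving group and the C1–C6 epoxide is rebuilt from a diene.
- Radical reduction (Bu3SnH, AIBN, benzene, 80 °C) gives the bromine-free lactone F2.
- K2CO3/MeOH at 0 °C opens lactone and carbonate to the β,γ-unsaturated triol ester F3.
- 2,2-Dimethoxypropane/PPTS masks the cis diol as the acetonide F4.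
- MsCl/Et3N gives the allylic C6 mesylate F5; DBU then removes the acidic H3 in a 1,4-elimination to the dienoate acetonide F6.
- mCPBA epoxidises the electron-richer C1=C6 bond anti to the acetonide, giving the epoxy acetonide F7.
- CSA/MeOH opens the epoxide at C1 and removes the acetonide, which returns the material to the route at 7.

Step 5. Acyl transfer may not discriminate O5 from O4 and O6, and a benzoate may migrate between the cis oxygens. Fallback, setting out from 8 and returning at 11: acylation is steered by protection and no longer by tin.
- t-Bu2Si(OTf)2/2,6-lutidine bridges the primary O7 and O4 as the six-membered silylene F8, as the 4,6-diol of galactosides does in the presence of a cis-3,4-diol.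
- BzCl (1.05 equiv)/pyridine at −40 °C acylates O5, the hydroxyl next to the axial silyl ether, to give the silylene benzoate F9.
- HF·pyridine removes the silylene to give the 5-O-benzoyl triol F10.
- BzCl/2,4,6-collidine at −40 °C then acylates only the primary allylic O7, giving 11.

Further compounds
F1 | step 1 | (1S,4S,7R,8R)-4-bromo-7,8-(carbonyldioxy)-2-oxabicyclo[2.2.2]oct-5-en-3-one (mirror image of 3) | O=C1O[C@H]2C=C[C@]1(Br)[C@@H]3OC(=O)O[C@H]23
F2 | step 2 | bromine-free lactone: 7,8-(carbonyldioxy)-2-oxabicyclo[2.2.2]oct-5-en-3-one with the configuration of 3 and H in place of Br | O=C1O[C@@H]2C=C[C@H]1[C@H]3OC(=O)O[C@@H]23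
F3 | step 2 | methyl 4,5,6-trihydroxycyclohex-2-ene-1-carboxylate with the configuration of 5 and H in place of Br | COC(=O)[C@H]1C=C[C@@H](O)[C@H](O)[C@@H]1O
F4 | step 2 | methyl 4-hydroxy-5,6-(isopropylidenedioxy)cyclohex-2-ene-1-carboxylate (acetonide of F3 on the cis diol) | COC(=O)[C@H]1C=C[C@@H](O)[C@@H]2OC(C)(C)O[C@H]12
F5 | step 2 | methyl 5,6-(isopropylidenedioxy)-4-(methanesulfonyloxy)cyclohex-2-ene-1-carboxylate (mesylate of F4) | COC(=O)[C@H]1C=C[C@@H](OS(C)(=O)=O)[C@@H]2OC(C)(C)O[C@H]12
F6 | step 2 | methyl (5S,6R)-5,6-(isopropylidenedioxy)cyclohexa-1,3-diene-1-carboxylate | COC(=O)C1=CC=C[C@@H]2OC(C)(C)O[C@H]12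
F7 | step 2 | 4,5-O-isopropylidene acetal of 6 (epoxide anti to the acetonide) | COC(=O)C1=C[C@H]2O[C@H]2[C@@H]3OC(C)(C)O[C@H]13
F8 | step 5 | 4,7-O-(di-tert-butylsilylene) derivative of 8 (target numbering) | CC(C)(C)[Si]1(C(C)(C)C)OCC2=C[C@H](OC)[C@@H](O)[C@H](O)[C@@H]2O1
F9 | step 5 | 5-O-benzoate of F8 | CC(C)(C)[Si]1(C(C)(C)C)OCC2=C[C@H](OC)[C@@H](O)[C@H](OC(=O)c3ccccc3)[C@@H]2O1
F10 | step 5 | 5-O-benzoyl triol (11 without the benzoyl group on O7) | OCC1=C[C@H](OC)[C@@H](O)[C@H](OC(=O)c2ccccc2)[C@@H]1O
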